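**Strategy.** Everything rests on cutting ring C of the flavone at O1–C8a, C4–C4a and O1–C2, which splits the target into a 3,4,5-trioxygenated benzyne (ring A) and an arylpropiolic acid (C2–C4 plus ring B). The key step exploits the ortho pair O1/C4-acyl on C8a/C4a of ring A and the C5 oxygen next to C4a, which steers the carboxylate to C8a. In one operation the aryne takes up the acid with oxygen-to-carbon acyl transfer and the resulting hydroxyaryl ynone closes the pyranone. The aryne precursor is an ortho-silylaryl triflate carrying benzyl ethers at the future O5/O6 and a MOM ether at O7, the only site to be sulfated.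

Key step: step 8

Assumption: the target is taken as the free hydrogen sulfate as drawn; the sulfate is carried as its sodium salt and protonated only in the last operation, cold, because the free acid is prone to hydrolysis. No compound of the main route has a stereocentre; enaminone 17 is drawn as the E isomer.

Step 1
Reactants: 1 2,3,4-trihydroxybenzaldehyde
Product: 2 2,3-dihydroxy-4-(methoxymethoxy)benzaldehyde
Conditions: MOMCl (1.0 equiv), K2CO3 (1.0 equiv), acetone, 0 °C to rt, N2
Reagents that add atoms: chloromethyl methyl ether, COCCl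
Why: Williamson-type O-alkylation in which one equivalent of weak base should ionise only the 4-hydroxyl, the most acidic one because it is para to the formyl group, while the 2-hydroxyl is held in a hydrogen bond to the carbonyl.

Step 2
Reactants: 2 2,3-dihydroxy-4-(methoxymethoxy)benzaldehyde
Product: 3 2,3-bis(benzyloxy)-4-(methoxymethoxy)benzaldehyde
Conditions: BnBr (2.4 equiv), K2CO3 (3 equiv), DMF, 60 °C
Reagents that add atoms: benzyl bromide, BrCc1ccccc1
Why: exhaustive Williamson etherification of the two remaining phenols under basic conditions that leave the MOM acetal untouched.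

Step 3
Reactants: 3 2,3-bis(benzyloxy)-4-(methoxymethoxy)benzaldehyde
Product: 5 2,3-bis(benzyloxy)-4-(methoxymethoxy)phenol, via aryl formate 4 (not isolated)
Conditions: mCPBA, CH2Cl2, 0 °C to rt; aq. NaHCO3 wash; then K2CO3 (cat.), MeOH, rt
Reagents that add atoms: 3-chloroperoxybenzoic acid, O=C(OO)c1cccc(Cl)c1
Why: Baeyer–Villiger (Dakin-type) oxidation in which the electron-rich aryl group with ortho and para oxygens migrates in preference to hydrogen, followed by methanolysis of the formate.

Step 4
Reactants: 5 2,3-bis(benzyloxy)-4-(methoxymethoxy)phenol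
Product: 6 2,3-bis(benzyloxy)-6-bromo-4-(methoxymethoxy)phenol
Conditions: NBS (1.0 equiv), i-Pr2NH (10 mol %), CH2Cl2, −40 °C to 0 °C
Reagents that add atoms: N-bromosuccinimide, O=C1CCC(=O)N1Br
Why: electrophilic aromatic bromination directed by the free hydroxyl, whose para position and one ortho position are blocked, so that only C6 (also para to the C3 benzyloxy group) should react.

Step 5
Reactants: 6 2,3-bis(benzyloxy)-6-bromo-4-(methoxymethoxy)phenol
Product: 9 2,3-bis(benzyloxy)-4-(methoxymethoxy)-6-(trimethylsilyl)phenyl trifluoromethanesulfonate, via aryl silyl ether 7 (not isolated), via lithium phenoxide 8 (not isolated)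
Conditions: HMDS, THF, 70 °C, then evaporation; n-BuLi (1.1 equiv), THF, −78 °C; Tf2O (1.2 equiv), −78 °C to 0 °C
Reagents that add atoms: hexamethyldisilazane, C[Si](C)(C)N[Si](C)(C)C; trifluoromethanesulfonic anhydride, O=S(=O)(OS(=O)(=O)C(F)(F)F)C(F)(F)F
Why: O-silylation, bromine–lithium exchange with 1,3 oxygen-to-carbon silyl shift (retro-Brook rearrangement) and O-triflation of the resulting phenoxide, the standard entry to ortho-silylaryl triflates, with the exchange at −78 °C expected to outrun deprotonation next to the MOM ether or at the benzylic positions.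

Step 6
Reactants: 10 3,4-bis(benzyloxy)benzaldehyde
Product: 11 1,2-bis(benzyloxy)-4-(2,2-dibromoethenyl)benzene
Conditions: CBr4 (2 equiv), PPh3 (4 equiv), CH2Cl2, 0 °C
Reagents that add atoms: carbon tetrabromide, BrC(Br)(Br)Br
Why: first stage of the Corey–Fuchs sequence, a Wittig-type dibromo-olefination of an aromatic aldehyde.

Step 7
Reactants: 11 1,2-bis(benzyloxy)-4-(2,2-dibromoethenyl)benzene
Product: 14 3-[3,4-bis(benzyloxy)phenyl]prop-2-ynoic acid, via lithium acetylide 12 (not isolated), via lithium carboxylate 13 (not isolated)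
Conditions: n-BuLi (2.2 equiv), THF, −78 °C; CO2, −78 °C to rt; aq. HCl
Reagents that add atoms: carbon dioxide, O=C=O
Why: second stage of the Corey–Fuchs sequence (bromine–lithium exchange, Fritsch–Buttenberg–Wiechell shift, deprotonation) followed by carboxylation of the acetylide.

Step 8
Reactants: 9 2,3-bis(benzyloxy)-4-(methoxymethoxy)-6-(trimethylsilyl)phenyl trifluoromethanesulfonate (1.5 equiv); 14 3-[3,4-bis(benzyloxy)phenyl]prop-2-ynoic acid
Product: 18 5,6-bis(benzyloxy)-2-[3,4-bis(benzyloxy)phenyl]-7-(methoxymethoxy)-4H-chromen-4-one, via aryne 15 (not isolated), via hydroxyaryl ynone 16 (not isolated), via enaminone 17 (not isolated)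
Conditions: CsF (4 equiv), THF, 125 °C, sealed tube; then Et2NH, EtOH, 60 °C
Reagents that add atoms: none
Why: Fluoride removes the silyl group of 9 and triflate departs, giving aryne 15 between the future C4a and C8a; the caesium carboxylate of 14 adds through oxygen to C8a, and the aryl anion left at C4a attacks the ester carbonyl through a four-membered transition state, so the acyl group moves from oxygen to carbon and the ortho-acyl phenoxide of 16 results. The closest known reaction type is the fluoride-induced insertion of arynes into the C–O bond of carboxylic acids to give ortho-hydroxyaryl ketones, combined with the amine-promoted cyclisation of ortho-hydroxyaryl ynones to flavones. Ring C closes through O1–C2 in a 6-endo mode: diethylamine, added only after the aryne is consumed because it would otherwise add to the aryne itself, adds to the ynone to give enaminone 17, whose amine-bearing carbon is attacked by the phenol with loss of the amine, which steers the closure away from the 5-exo path to an aurone. No stereocentre is formed. The step needs regioselective addition to the unsymmetrical aryne, and the C5 benzyloxy group secures it by directing the nucleophile to the remote carbon C8a, flanked only by C8–H, and by stabilising the negative charge at the adjacent C4a inductively; the C6 oxygen para to C8a reinforces this and the C7 oxygen opposes it only weakly. The high temperature and the excess of 9 are chosen to favour acyl migration over protonation of the aryl anion, which would stop at the aryl ester.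

Step 9
Reactants: 18 5,6-bis(benzyloxy)-2-[3,4-bis(benzyloxy)phenyl]-7-(methoxymethoxy)-4H-chromen-4-one
Product: 19 5,6-bis(benzyloxy)-2-[3,4-bis(benzyloxy)phenyl]-7-hydroxy-4H-chromen-4-one
Conditions: conc. HCl (cat.), MeOH–THF, 50 °C
Reagents that add atoms: none
Why: acid-catalysed acetal exchange with methanol removes the MOM group under conditions too mild to cleave the benzyl ethers, including the more labile one at C5.

Step 10
Reactants: 19 5,6-bis(benzyloxy)-2-[3,4-bis(benzyloxy)phenyl]-7-hydroxy-4H-chromen-4-one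
Product: 21 sodium 5,6-bis(benzyloxy)-2-[3,4-bis(benzyloxy)phenyl]-4-oxo-4H-chromen-7-yl sulfate, via pyridinium sulfate 20 (not isolated)
Conditions: SO3·pyridine (5 equiv), pyridine, 50 °C; then aq. NaHCO3
Reagents that add atoms: sulfur trioxide–pyridine complex, O=S(=O)([O-])[n+]1ccccc1; sodium hydrogencarbonate, [Na+].OC(=O)[O-]
Why: O-sulfation of the only free phenol with an amine–sulfur trioxide complex, with exchange of pyridinium for sodium because pyridine would suppress the later hydrogenolysis of aryl benzyl ethers.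

Step 11
Reactants: 21 sodium 5,6-bis(benzyloxy)-2-[3,4-bis(benzyloxy)phenyl]-4-oxo-4H-chromen-7-yl sulfate
Product: 23 6-hydroxyluteolin 7-sulfate (2-(3,4-dihydroxyphenyl)-5,6-dihydroxy-4-oxo-4H-chromen-7-yl hydrogen sulfate), via sodium salt 22 (not isolated)
Conditions: H2 (1 atm), 10% Pd/C, MeOH–THF, rt, exclusion of air; then aq. HCl (1.0 equiv), 0 °C, C18 desalting, freeze-drying
Reagents that add atoms: none
Why: catalytic hydrogenolysis of the four benzyl ethers, to which the aryl sulfate monoester anion and the conjugated C2–C3 double bond of the chromone should be inert at atmospheric pressure, followed by protonation of the sulfate.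

**Compound list**

1 | 2,3,4-trihydroxybenzaldehyde | O=Cc1ccc(O)c(O)c1O | starting material
2 | 2,3-dihydroxy-4-(methoxymethoxy)benzaldehyde | O=Cc1ccc(OCOC)c(O)c1O | intermediate
3 | 2,3-bis(benzyloxy)-4-(methoxymethoxy)benzaldehyde | O=Cc1ccc(OCOC)c(OCc2ccccc2)c1OCc1ccccc1 | intermediate
4 | 2,3-bis(benzyloxy)-4-(methoxymethoxy)phenyl formate | O=COc1ccc(OCOC)c(OCc2ccccc2)c1OCc1ccccc1 | intermediate
5 | 2,3-bis(benzyloxy)-4-(methoxymethoxy)phenol | Oc1ccc(OCOC)c(OCc2ccccc2)c1OCc1ccccc1 | intermediate
6 | 2,3-bis(benzyloxy)-6-bromo-4-(methoxymethoxy)phenol | Oc1c(Br)cc(OCOC)c(OCc2ccccc2)c1OCc1ccccc1 | intermediate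
7 | [2,3-bis(benzyloxy)-6-bromo-4-(methoxymethoxy)phenoxy]trimethylsilane | C[Si](C)(C)Oc1c(Br)cc(OCOC)c(OCc2ccccc2)c1OCc1ccccc1 | intermediate
8 | lithium 2,3-bis(benzyloxy)-4-(methoxymethoxy)-6-(trimethylsilyl)phenoxide | [Li+].[O-]c1c([Si](C)(C)C)cc(OCOC)c(OCc2ccccc2)c1OCc1ccccc1 | intermediate
9 | 2,3-bis(benzyloxy)-4-(methoxymethoxy)-6-(trimethylsilyl)phenyl trifluoromethanesulfonate | C[Si](C)(C)c1cc(OCOC)c(OCc2ccccc2)c(OCc2ccccc2)c1OS(=O)(=O)C(F)(F)F | intermediate
10 | 3,4-bis(benzyloxy)benzaldehyde | O=Cc1ccc(OCc2ccccc2)c(OCc2ccccc2)c1 | starting material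
11 | 1,2-bis(benzyloxy)-4-(2,2-dibromoethenyl)benzene | BrC(Br)=Cc1ccc(OCc2ccccc2)c(OCc2ccccc2)c1 | intermediate
12 | lithium [3,4-bis(benzyloxy)phenyl]acetylide | [Li+].[C-]#Cc1ccc(OCc2ccccc2)c(OCc2ccccc2)c1 | intermediate
13 | lithium 3-[3,4-bis(benzyloxy)phenyl]prop-2-ynoate | [Li+].[O-]C(=O)C#Cc1ccc(OCc2ccccc2)c(OCc2ccccc2)c1 | intermediate
14 | 3-[3,4-bis(benzyloxy)phenyl]prop-2-ynoic acid | O=C(O)C#Cc1ccc(OCc2ccccc2)c(OCc2ccccc2)c1 | intermediate
15 | 3,4-bis(benzyloxy)-5-(methoxymethoxy)benzyne (1,2-didehydrobenzene) | COCOC1=CC#CC(OCc2ccccc2)=C1OCc1ccccc1 | intermediate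
16 | 1-[2,3-bis(benzyloxy)-6-hydroxy-4-(methoxymethoxy)phenyl]-3-[3,4-bis(benzyloxy)phenyl]prop-2-yn-1-one (present as its caesium phenoxide until ethanol is added) | O=C(C#Cc1ccc(OCc2ccccc2)c(OCc2ccccc2)c1)c1c(O)cc(OCOC)c(OCc2ccccc2)c1OCc1ccccc1 | intermediate
17 | (E)-1-[2,3-bis(benzyloxy)-6-hydroxy-4-(methoxymethoxy)phenyl]-3-[3,4-bis(benzyloxy)phenyl]-3-(diethylamino)prop-2-en-1-one | CCN(CC)/C(=C/C(=O)c1c(O)cc(OCOC)c(OCc2ccccc2)c1OCc1ccccc1)c1ccc(OCc2ccccc2)c(OCc2ccccc2)c1 | intermediate
18 | 5,6-bis(benzyloxy)-2-[3,4-bis(benzyloxy)phenyl]-7-(methoxymethoxy)-4H-chromen-4-one | O=c1cc(-c2ccc(OCc3ccccc3)c(OCc3ccccc3)c2)oc2cc(OCOC)c(OCc3ccccc3)c(OCc3ccccc3)c12 | intermediate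
19 | 5,6-bis(benzyloxy)-2-[3,4-bis(benzyloxy)phenyl]-7-hydroxy-4H-chromen-4-one | O=c1cc(-c2ccc(OCc3ccccc3)c(OCc3ccccc3)c2)oc2cc(O)c(OCc3ccccc3)c(OCc3ccccc3)c12 | intermediate
20 | pyridinium 5,6-bis(benzyloxy)-2-[3,4-bis(benzyloxy)phenyl]-4-oxo-4H-chromen-7-yl sulfate | O=c1cc(-c2ccc(OCc3ccccc3)c(OCc3ccccc3)c2)oc2cc(OS(=O)(=O)[O-])c(OCc3ccccc3)c(OCc3ccccc3)c12.c1cc[nH+]cc1 | intermediate
21 | sodium 5,6-bis(benzyloxy)-2-[3,4-bis(benzyloxy)phenyl]-4-oxo-4H-chromen-7-yl sulfate | O=c1cc(-c2ccc(OCc3ccccc3)c(OCc3ccccc3)c2)oc2cc(OS(=O)(=O)[O-])c(OCc3ccccc3)c(OCc3ccccc3)c12.[Na+] | intermediate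
22 | sodium 2-(3,4-dihydroxyphenyl)-5,6-dihydroxy-4-oxo-4H-chromen-7-yl sulfate | O=c1cc(-c2ccc(O)c(O)c2)oc2cc(OS(=O)(=O)[O-])c(O)c(O)c12.[Na+] | intermediate
23 | 6-hydroxyluteolin 7-sulfate | O=c1cc(-c2ccc(O)c(O)c2)oc2cc(OS(=O)(=O)O)c(O)c(O)c12 | target

**Step count.** Total: 11 steps. Longest linear sequence: 9 steps (steps 1–5 and 8–11); the ring B acid is made in 2 steps (6–7) and joins at step 8.

**Steps most likely to fail**

Step 8. The aryl anion formed after carboxylate addition may be protonated before the acyl group migrates, so that the sequence stops at O-arylation. The propiolate may also lose CO2 at 125 °C, and the phenoxide may close 5-exo before diethylamine is added. The fallback joins ring A to the C4 carbon by a different, established aryne reaction. It sets out from 9 and 11. The aryne generated from 9 with CsF in DMF at rt inserts into the C=O bond of the formamide with the same regiochemical bias, and aqueous work-up gives 2,3-bis(benzyloxy)-6-hydroxy-4-(methoxymethoxy)benzaldehyde F1. Dibromo-olefin 11, treated with n-BuLi as in step 7 but quenched with water in place of CO2, gives 1,2-bis(benzyloxy)-4-ethynylbenzene F2. Its lithium acetylide 12 (2.5 equiv, from F2 and n-BuLi, THF, −78 °C to 0 °C; the first equivalent serves as base for the phenol) adds to the aldehyde to give racemic 3,4-bis(benzyloxy)-2-{3-[3,4-bis(benzyloxy)phenyl]-1-hydroxyprop-2-yn-1-yl}-5-(methoxymethoxy)phenol F3. MnO2 in CH2Cl2 should oxidise the benzylic, propargylic carbinol to ynone 16, where the route is rejoined; Et2NH in EtOH then closes 16 to 18 as in step 8.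

Step 4. Bromination may occur at C5 beside the MOM ether, run on to a dibromide, or give way to oxidation of the electron-rich 4-alkoxyphenol to a quinone. The fallback places the silyl group by directed ortho-metalation and avoids electrophilic halogenation altogether. It sets out from 5 and returns at 9, so that it replaces steps 4 and 5. Phenol 5 with ClC(O)NEt2 and K2CO3 in MeCN at reflux gives 2,3-bis(benzyloxy)-4-(methoxymethoxy)phenyl N,N-diethylcarbamate F4. s-BuLi/TMEDA in THF at −78 °C followed by TMSCl should silylate the position ortho to the carbamate, the strongest directing group on the ring, to give 2,3-bis(benzyloxy)-4-(methoxymethoxy)-6-(trimethylsilyl)phenyl N,N-diethylcarbamate F5. LiAlH4 in THF at 0 °C to rt cleaves the carbamate to 2,3-bis(benzyloxy)-4-(methoxymethoxy)-6-(trimethylsilyl)phenol F6, and Tf2O with pyridine in CH2Cl2 at 0 °C gives 9.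

Step 10. Sulfation of the acidic, poorly nucleophilic 7-hydroxyl may stay incomplete, or the sulfate may be lost by hydrolysis while the amphiphilic salt is isolated. The fallback introduces the sulfate in masked, neutral form. It sets out from 19 and returns at 21. Phenol 19 with 2,2,2-trichloroethyl chlorosulfate, Et3N and DMAP in THF gives 5,6-bis(benzyloxy)-2-[3,4-bis(benzyloxy)phenyl]-4-oxo-4H-chromen-7-yl 2,2,2-trichloroethyl sulfate F7, a diester that can be chromatographed on silica. Zinc dust with HCO2NH4 in MeOH removes the trichloroethyl group by reductive fragmentation and gives ammonium 5,6-bis(benzyloxy)-2-[3,4-bis(benzyloxy)phenyl]-4-oxo-4H-chromen-7-yl sulfate F8. Washing with aq. NaHCO3 exchanges the cation and gives 21.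

**Further compounds**

F1 | step 8 | 2,3-bis(benzyloxy)-6-hydroxy-4-(methoxymethoxy)benzaldehyde | O=Cc1c(O)cc(OCOC)c(OCc2ccccc2)c1OCc1ccccc1
F2 | step 8 | 1,2-bis(benzyloxy)-4-ethynylbenzene | C#Cc1ccc(OCc2ccccc2)c(OCc2ccccc2)c1
F3 | step 8 | racemic 3,4-bis(benzyloxy)-2-{3-[3,4-bis(benzyloxy)phenyl]-1-hydroxyprop-2-yn-1-yl}-5-(methoxymethoxy)phenol | OC(C#Cc1ccc(OCc2ccccc2)c(OCc2ccccc2)c1)c1c(O)cc(OCOC)c(OCc2ccccc2)c1OCc1ccccc1
F4 | step 4 | 2,3-bis(benzyloxy)-4-(methoxymethoxy)phenyl N,N-diethylcarbamate | CCN(CC)C(=O)Oc1ccc(OCOC)c(OCc2ccccc2)c1OCc1ccccc1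
F5 | step 4 | 2,3-bis(benzyloxy)-4-(methoxymethoxy)-6-(trimethylsilyl)phenyl N,N-diethylcarbamate | CCN(CC)C(=O)Oc1c([Si](C)(C)C)cc(OCOC)c(OCc2ccccc2)c1OCc1ccccc1
F6 | step 4 | 2,3-bis(benzyloxy)-4-(methoxymethoxy)-6-(trimethylsilyl)phenol | Oc1c([Si](C)(C)C)cc(OCOC)c(OCc2ccccc2)c1OCc1ccccc1
F7 | step 10 | 5,6-bis(benzyloxy)-2-[3,4-bis(benzyloxy)phenyl]-4-oxo-4H-chromen-7-yl 2,2,2-trichloroethyl sulfate | O=c1cc(-c2ccc(OCc3ccccc3)c(OCc3ccccc3)c2)oc2cc(OS(=O)(=O)OCC(Cl)(Cl)Cl)c(OCc3ccccc3)c(OCc3ccccc3)c12
F8 | step 10 | ammonium 5,6-bis(benzyloxy)-2-[3,4-bis(benzyloxy)phenyl]-4-oxo-4H-chromen-7-yl sulfate | O=c1cc(-c2ccc(OCc3ccccc3)c(OCc3ccccc3)c2)oc2cc(OS(=O)(=O)[O-])c(OCc3ccccc3)c(OCc3ccccc3)c12.[NH4+]
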